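**Retrosynthetic overview**
- Hansfordiol A ⇒ cut the aryl–CH2 bond: 5-iodoresorcinol + (S)-heptadec-16-en-2-ol, joined last by a light-driven anti-Markovnikov radical hydroarylation, no protecting groups.
- (S)-Heptadec-16-en-2-ol ⇒ cut C3–C4: (S)-propylene oxide (carries the only stereocentre) + tetradec-13-enyl Grignard.
- 14-Chlorotetradec-1-ene ⇒ cut C11–C12: undec-10-enyl Grignard + 1-bromo-3-chloropropane.
- Rings: the resorcinol ring is bought; no ring is formed in the route.

Assumption: 14-halotetradec-1-enes are not dependable stock items, so the C14 alkenyl unit is made in step 1 from commodity 11-bromoundec-1-ene; 5-iodoresorcinol is taken as a catalogue compound.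

**Step 1**
Reactants: 1 11-bromoundec-1-ene; 2 1-bromo-3-chloropropane
Product: 4 14-chlorotetradec-1-ene, via undec-10-enylmagnesium bromide 3 (not isolated)
Conditions: Mg, THF, 40 °C; then added to 2 (1.3 equiv), Li2CuCl4 (2 mol%), THF, −10 → 20 °C
Reagents that add atoms: magnesium, [Mg] (held only in intermediate 3, not in 4)
Why: Cu-catalysed Kochi sp3–sp3 Grignard cross-coupling, in which the alkylcuprate displaces the primary bromide of 2 much faster than the chloride, so one C–C bond forms and the chloride is kept as the handle for step 2 (no stereocentre involved).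

**Step 2**
Reactants: 4 14-chlorotetradec-1-ene; 5 (S)-2-methyloxirane ((S)-propylene oxide)
Product: 7 (S)-heptadec-16-en-2-ol, via tetradec-13-enylmagnesium chloride 6 (not isolated)
Conditions: Mg (cat. I2), THF, reflux; then CuI (10 mol%), 5 (1.5 equiv), THF, −30 → 0 °C; 1 M HCl
Reagents that add atoms: magnesium, [Mg] (held only in intermediate 6, not in 7)
Why: Cu(I)-catalysed Grignard opening of a terminal epoxide by SN2 attack at the unsubstituted CH2; no bond to the stereocentre is made or broken, so the (S) centre bought in 5 becomes C2 (S) of 7.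

**Step 3**
Reactants: 7 (S)-heptadec-16-en-2-ol; 8 5-iodobenzene-1,3-diol (5-iodoresorcinol)
Product: 9 Hansfordiol A, 5-[(16S)-16-hydroxyheptadecyl]benzene-1,3-diol
Conditions: 8 (3 equiv), N-phenylphenothiazine (PTH, 5 mol%), CySH (5 mol%), HCO2Na (3 equiv), DMSO/t-BuOH 1:1 (+5% H2O), 390 nm LEDs, Ar, 30 °C
Reagents that add atoms: none
Why: Proposed new method: photoexcited PTH (E* about −2.1 V vs SCE) cleaves the C–I bond of 8 by dissociative electron transfer, the 3,5-dihydroxyphenyl σ-radical adds to the terminal CH2 of 7 (k about 10^8 M−1 s−1, strictly anti-Markovnikov), the secondary alkyl radical takes H from the thiol, and the thiyl radical takes H from formate to give CO2•−, which reduces PTH•+ or another molecule of 8 and carries a chain; the H-bond-accepting DMSO/t-BuOH medium ties up the ArO–H groups so they are slow H-atom donors, excess 8 lets the alkene be the limiting partner, and the stereocentre fifteen carbons away is untouched; the closest known reaction type is the photoredox aryl-radical anti-Markovnikov hydroarylation of alkenes with halopyridines and protected aryl halides (thiol HAT co-catalyst, formate or Hantzsch ester as reductant, alkene in excess), which has not been shown with an unprotected halo-resorcinol or with an unactivated long-chain alkenol as the limiting partner.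

**Compound list**
1 | 11-bromoundec-1-ene | BrCCCCCCCCCC=C | starting material
2 | 1-bromo-3-chloropropane | ClCCCBr | starting material
3 | undec-10-enylmagnesium bromide | C=CCCCCCCCCC[Mg]Br | intermediate
4 | 14-chlorotetradec-1-ene | ClCCCCCCCCCCCCC=C | intermediate
5 | (S)-2-methyloxirane | C[C@H]1CO1 | starting material
6 | tetradec-13-enylmagnesium chloride | C=CCCCCCCCCCCCC[Mg]Cl | intermediate
7 | (S)-heptadec-16-en-2-ol | C[C@H](O)CCCCCCCCCCCCCC=C | intermediate
8 | 5-iodobenzene-1,3-diol | Oc1cc(O)cc(I)c1 | starting material
9 | Hansfordiol A, 5-[(16S)-16-hydroxyheptadecyl]benzene-1,3-diol | C[C@H](O)CCCCCCCCCCCCCCCc1cc(O)cc(O)c1 | target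

**Total step count:** 3
**Longest linear sequence:** 3 steps (1 → 4 → 7 → 9)

**Steps most likely to fail**

1. Step 3 (the proposed new hydroarylation). The aryl radical may be reduced to resorcinol by thiol, formate or solvent before it adds to the alkene. The thiol may also add to the alkene, or phenoxyl radicals may form. The fallback uses known two-electron chemistry; it sets out from 7 and comes back at 9. 7 is hydroborated with 9-BBN (2.2 equiv, THF, 0 → 25 °C; one equivalent is taken up by the hydroxyl) to give (S)-9-[16-(9-borabicyclo[3.3.1]nonan-9-yloxy)heptadecyl]-9-borabicyclo[3.3.1]nonane F5, which is used in the same flask. A B-alkyl Suzuki–Miyaura coupling with 1,3-bis(benzyloxy)-5-bromobenzene (PdCl2(dppf) 3 mol%, aq. K3PO4, THF/DMF, 60 °C) gives (S)-17-[3,5-bis(benzyloxy)phenyl]heptadecan-2-ol F6. Hydrogenolysis (H2 1 atm, Pd/C, EtOAc/EtOH, 25 °C) then gives 9. The stereocentre is not involved at any point.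

2. Step 2. Grignard formation from the primary chloride may be sluggish or give Wurtz dimer, and magnesium halide may open the epoxide to a halohydrin. The fallback changes the nucleophile and builds the terminal alkene by isomerisation; it sets out from 5 and comes back at 7. Tetradec-1-yne is deprotonated (n-BuLi, THF/DMPU, −78 °C) to lithium tetradec-1-yn-1-ide F2. This opens 5 at the CH2 carbon (−78 → 25 °C, then 1 M HCl) to give (S)-heptadec-4-yn-2-ol F3 with the stereocentre untouched. An alkyne zipper isomerisation (KH, 1,3-diaminopropane, 0 → 25 °C) moves the triple bond to the chain end to give (S)-heptadec-16-yn-2-ol F4; the carbinol centre is held as its alkoxide and keeps its configuration. Semi-hydrogenation (H2, Lindlar catalyst, quinoline, hexane) gives 7.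

3. Step 1. Homocoupling to docosa-1,21-diene or a second coupling at the C–Cl end would give products that are hard to separate from 4. The fallback replaces the cross-coupling with a strained-ether opening followed by functional-group exchange; it sets out from 3 (made from 1 as in step 1) and comes back at 4. Grignard 3 opens oxetane (CuI 10 mol%, THF, 0 → 40 °C, then 1 M HCl) to give tetradec-13-en-1-ol F1. An Appel chlorination (PPh3, CCl4, CH2Cl2, 40 °C) converts this into 4.

**Further compounds**
F1 | step 1 | tetradec-13-en-1-ol | OCCCCCCCCCCCCC=C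
F2 | step 2 | lithium tetradec-1-yn-1-ide | [Li]C#CCCCCCCCCCCCC
F3 | step 2 | (S)-heptadec-4-yn-2-ol | C[C@H](O)CC#CCCCCCCCCCCCC
F4 | step 2 | (S)-heptadec-16-yn-2-ol | C[C@H](O)CCCCCCCCCCCCCC#C
F5 | step 3 | (S)-9-[16-(9-borabicyclo[3.3.1]nonan-9-yloxy)heptadecyl]-9-borabicyclo[3.3.1]nonane | C[C@H](OB1C2CCCC1CCC2)CCCCCCCCCCCCCCCB1C2CCCC1CCC2
F6 | step 3 | (S)-17-[3,5-bis(benzyloxy)phenyl]heptadecan-2-ol | C[C@H](O)CCCCCCCCCCCCCCCc1cc(OCc2ccccc2)cc(OCc2ccccc2)c1
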